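**Assumption:** commercial natural phytol is the (2E,7R,11R) isomer; 1,3-diones are drawn as diketo tautomers.

## Retrosynthetic overview

1. The C9 acetyl comes from Markovnikov hydration of an ethynyl carbinol; the C7/C8 methyls and the enone are added last to a spiro cyclopentanone (α-methylation, Saegusa, cuprate addition, Saegusa).
2. The oxolane ring and both ring stereocentres come from hydroxyl-directed epoxidation of a (1R)-cyclopentenol and 5-exo opening by the side-chain tertiary alcohol (inversion at the spiro carbon); the carbinol comes from CBS reduction of a 2-alkyl-3-alkynylcyclopentenone.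
3. That enone comes from a 2-alkylcyclopentane-1,3-dione (Stork–Danheiser). The key C–C bond is an intermolecular aldol (Knoevenagel-type) condensation of cyclopentane-1,3-dione with a C20 β-silyloxy aldehyde, reduced in situ.
4. The aldehyde comes from natural phytol: Sharpless epoxidation and Red-Al opening set the tertiary carbinol (future C2).
5. Ring order: the carbocycle is bought (cyclopentane-1,3-dione); the oxolane is the only ring formed (step 9).

## Route

Step 1
Reactants: 1 (2E,7R,11R)-3,7,11,15-tetramethylhexadec-2-en-1-ol (natural phytol)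
Product: 2 [(2R,3R)-3-methyl-3-[(4R,8R)-4,8,12-trimethyltridecyl]oxiran-2-yl]methanol
Conditions: Ti(OiPr)4 (10 mol %), D-(−)-diethyl tartrate (12 mol %), t-BuOOH, 4 Å MS, CH2Cl2, −20 °C
Reagents that add atoms: tert-butyl hydroperoxide CC(C)(C)OO
Why: Sharpless asymmetric epoxidation of the trisubstituted E-allylic alcohol, where D-(−)-tartrate delivers oxygen to the face that gives the (2R,3R)-epoxide (geraniol precedent) and so fixes the future oxolane C2.

Step 2
Reactants: 2 [(2R,3R)-3-methyl-3-[(4R,8R)-4,8,12-trimethyltridecyl]oxiran-2-yl]methanol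
Product: 3 (3R,7R,11R)-3,7,11,15-tetramethylhexadecane-1,3-diol
Conditions: NaAlH2(OCH2CH2OMe)2 (Red-Al), THF, 0 °C → rt; aq. potassium sodium tartrate
Reagents that add atoms: none
Why: Regioselective reductive opening of a 2,3-epoxy alcohol, in which the aluminate bound to the primary oxygen delivers hydride to C2 and leaves the C3–O bond and its configuration untouched.

Step 3
Reactants: 3 (3R,7R,11R)-3,7,11,15-tetramethylhexadecane-1,3-diol
Product: 4 (3R,7R,11R)-3,7,11,15-tetramethyl-1,3-bis(triethylsilyloxy)hexadecane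
Conditions: Et3SiOTf (2.5 equiv), 2,6-lutidine, CH2Cl2, −78 → 0 °C
Reagents that add atoms: triethylsilyl trifluoromethanesulfonate CC[Si](CC)(CC)OS(=O)(=O)C(F)(F)F
Why: Silyl triflate silylation caps both hydroxyls, the tertiary one included, so that no free β-hydroxy aldehyde (retro-aldol, dehydration) is ever formed.

Step 4
Reactants: 4 (3R,7R,11R)-3,7,11,15-tetramethyl-1,3-bis(triethylsilyloxy)hexadecane
Product: 5 (3R,7R,11R)-3,7,11,15-tetramethyl-3-(triethylsilyloxy)hexadecanal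
Conditions: (COCl)2, DMSO, CH2Cl2, −78 → −40 °C; Et3N, −78 °C → rt
Reagents that add atoms: none
Why: Swern oxidation in which the chlorosulfonium species cleaves only the unhindered primary triethylsilyl ether and oxidises it directly to the aldehyde, while the hindered tertiary silyl ether survives.

Step 5
Reactants: 5 (3R,7R,11R)-3,7,11,15-tetramethyl-3-(triethylsilyloxy)hexadecanal; 6 cyclopentane-1,3-dione
Product: 8 2-[(3R,7R,11R)-3,7,11,15-tetramethyl-3-(triethylsilyloxy)hexadecyl]cyclopentane-1,3-dione, via alkylidene dione 7 (not isolated)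
Conditions: diethyl 2,6-dimethyl-1,4-dihydropyridine-3,5-dicarboxylate (Hantzsch ester, 1.1 equiv), L-proline (20 mol %), CH2Cl2, 25 °C
Reagents that add atoms: none
Why: Intermolecular aldol condensation of Knoevenagel type (dione enol adds to the proline-activated aldehyde, water is lost) joins the two fragments, and the electrophilic alkylidene dione is reduced at once by hydride transfer from the Hantzsch ester, which prevents double addition.

Step 6
Reactants: 8 2-[(3R,7R,11R)-3,7,11,15-tetramethyl-3-(triethylsilyloxy)hexadecyl]cyclopentane-1,3-dione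
Product: 9 3-methoxy-2-[(3R,7R,11R)-3,7,11,15-tetramethyl-3-(triethylsilyloxy)hexadecyl]cyclopent-2-en-1-one
Conditions: Me3SiCHN2, MeOH/toluene 1:4, 0 °C → rt
Reagents that add atoms: (trimethylsilyl)diazomethane C[Si](C)(C)C=[N+]=[N-]
Why: O-Methylation of the vinylogous acid gives the vinylogous ester, and the symmetrical dione can give only one enol ether.

Step 7
Reactants: 9 3-methoxy-2-[(3R,7R,11R)-3,7,11,15-tetramethyl-3-(triethylsilyloxy)hexadecyl]cyclopent-2-en-1-one
Product: 11 2-[(3R,7R,11R)-3-hydroxy-3,7,11,15-tetramethylhexadecyl]-3-[(trimethylsilyl)ethynyl]cyclopent-2-en-1-one, via acetylide adduct 10 (not isolated)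
Conditions: Me3SiC≡CH, n-BuLi, THF, −78 °C, then 9, −78 → 0 °C; 2 M HCl, THF, rt
Reagents that add atoms: (trimethylsilyl)acetylene C#C[Si](C)(C)C; water O
Why: Stork–Danheiser sequence (1,2-addition of the lithium acetylide to the vinylogous ester, then acid hydrolysis with carbonyl transposition) gives the 3-alkynyl enone, and the aqueous acid also removes the tertiary triethylsilyl ether.

Step 8
Reactants: 11 2-[(3R,7R,11R)-3-hydroxy-3,7,11,15-tetramethylhexadecyl]-3-[(trimethylsilyl)ethynyl]cyclopent-2-en-1-one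
Product: 12 (1R)-2-[(3R,7R,11R)-3-hydroxy-3,7,11,15-tetramethylhexadecyl]-3-[(trimethylsilyl)ethynyl]cyclopent-2-en-1-ol
Conditions: (S)-1-methyl-3,3-diphenyltetrahydro-1H,3H-pyrrolo[1,2-c][1,3,2]oxazaborole ((S)-Me-CBS, 0.3 equiv), catecholborane (3 equiv), toluene, −78 → −40 °C; MeOH
Reagents that add atoms: none
Why: Corey–Bakshi–Shibata reduction, in which the (S)-oxazaborolidine treats the α-substituted alkenyl side as the large group and gives the (1R)-alcohol (same sense as (R)-1-phenylethanol from acetophenone), while catecholborane gives only 1,2-reduction and spares the alkyne.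

Step 9
Reactants: 12 (1R)-2-[(3R,7R,11R)-3-hydroxy-3,7,11,15-tetramethylhexadecyl]-3-[(trimethylsilyl)ethynyl]cyclopent-2-en-1-ol
Product: 14 (2R,5S,6R,9R)-2-methyl-6-[(trimethylsilyl)ethynyl]-2-[(4R,8R)-4,8,12-trimethyltridecyl]-1-oxaspiro[4.4]nonane-6,9-diol, via syn-epoxy alcohol 13 (not isolated)
Conditions: VO(acac)2 (5 mol %), t-BuOOH (decane), CH2Cl2, 0 °C → rt; then (1S)-camphor-10-sulfonic acid (10 mol %), rt
Reagents that add atoms: tert-butyl hydroperoxide CC(C)(C)OO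
Why: VO(acac)2 hydroxyl-directed epoxidation places the epoxide on the face of the ring OH, and the side-chain tertiary alcohol opens it 5-exo-tet with inversion at the chain-bearing carbon (the alkynyl-substituted carbon is electronically disfavoured), so the spiro C–O bond is trans and the new tertiary OH cis to the directing hydroxyl, which sets both ring stereocentres of the target.

Step 10
Reactants: 14 (2R,5S,6R,9R)-2-methyl-6-[(trimethylsilyl)ethynyl]-2-[(4R,8R)-4,8,12-trimethyltridecyl]-1-oxaspiro[4.4]nonane-6,9-diol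
Product: 15 (2R,5R,9R)-9-hydroxy-2-methyl-9-[(trimethylsilyl)ethynyl]-2-[(4R,8R)-4,8,12-trimethyltridecyl]-1-oxaspiro[4.4]nonan-6-one
Conditions: 1,1,1-triacetoxy-1,1-dihydro-1,2-benziodoxol-3(1H)-one (Dess–Martin periodinane), NaHCO3, CH2Cl2, 0 °C → rt
Reagents that add atoms: none
Why: Dess–Martin oxidation converts the only secondary alcohol into the ketone, the tertiary alcohol cannot be oxidised, and the buffered neutral medium avoids retro-aldol cleavage.

Step 11
Reactants: 15 (2R,5R,9R)-9-hydroxy-2-methyl-9-[(trimethylsilyl)ethynyl]-2-[(4R,8R)-4,8,12-trimethyltridecyl]-1-oxaspiro[4.4]nonan-6-one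
Product: 16 (2R,5R,9R)-2-methyl-9-[(trimethylsilyl)ethynyl]-9-(trimethylsilyloxy)-2-[(4R,8R)-4,8,12-trimethyltridecyl]-1-oxaspiro[4.4]nonan-6-one
Conditions: N-(trimethylsilyl)imidazole, CH2Cl2, 40 °C
Reagents that add atoms: N-(trimethylsilyl)imidazole C[Si](C)(C)n1ccnc1
Why: Silylation with the silyl imidazole caps the hindered tertiary alcohol without enolising the ketone, so that no β-alkoxide (retro-aldol) can form in the base steps that follow.

Step 12
Reactants: 16 (2R,5R,9R)-2-methyl-9-[(trimethylsilyl)ethynyl]-9-(trimethylsilyloxy)-2-[(4R,8R)-4,8,12-trimethyltridecyl]-1-oxaspiro[4.4]nonan-6-one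
Product: 17 (2R,5R,9R)-2,7-dimethyl-9-[(trimethylsilyl)ethynyl]-9-(trimethylsilyloxy)-2-[(4R,8R)-4,8,12-trimethyltridecyl]-1-oxaspiro[4.4]nonan-6-one (both C7 epimers)
Conditions: LiN(iPr)2, THF, −78 °C; MeI, −78 → −30 °C
Reagents that add atoms: iodomethane CI
Why: Enolate alkylation is regiospecific because the spiro carbon is quaternary and only C7 can be deprotonated, and the new C7 centre is irrelevant since it becomes sp2 in step 14.

Step 13
Reactants: 17 (2R,5R,9R)-2,7-dimethyl-9-[(trimethylsilyl)ethynyl]-9-(trimethylsilyloxy)-2-[(4R,8R)-4,8,12-trimethyltridecyl]-1-oxaspiro[4.4]nonan-6-one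
Product: 18 (2R,5S,9R)-2,7-dimethyl-6,9-bis(trimethylsilyloxy)-9-[(trimethylsilyl)ethynyl]-2-[(4R,8R)-4,8,12-trimethyltridecyl]-1-oxaspiro[4.4]non-6-ene
Conditions: Me3SiOTf, Et3N, CH2Cl2, 0 °C
Reagents that add atoms: trimethylsilyl trifluoromethanesulfonate C[Si](C)(C)OS(=O)(=O)C(F)(F)F
Why: Soft enolisation and O-silylation give the only possible silyl enol ether (C6=C7), the substrate for Saegusa oxidation.

Step 14
Reactants: 18 (2R,5S,9R)-2,7-dimethyl-6,9-bis(trimethylsilyloxy)-9-[(trimethylsilyl)ethynyl]-2-[(4R,8R)-4,8,12-trimethyltridecyl]-1-oxaspiro[4.4]non-6-ene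
Product: 19 (2R,5R,9R)-2,7-dimethyl-9-[(trimethylsilyl)ethynyl]-9-(trimethylsilyloxy)-2-[(4R,8R)-4,8,12-trimethyltridecyl]-1-oxaspiro[4.4]non-7-en-6-one
Conditions: Pd(OAc)2 (1.1 equiv), MeCN, rt
Reagents that add atoms: none
Why: Saegusa–Ito oxidation, in which the palladium enolate undergoes β-hydride elimination toward C8 to give the endocyclic 2-methyl enone.

Step 15
Reactants: 19 (2R,5R,9R)-2,7-dimethyl-9-[(trimethylsilyl)ethynyl]-9-(trimethylsilyloxy)-2-[(4R,8R)-4,8,12-trimethyltridecyl]-1-oxaspiro[4.4]non-7-en-6-one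
Product: 20 (2R,5S,9R)-2,7,8-trimethyl-6,9-bis(trimethylsilyloxy)-9-[(trimethylsilyl)ethynyl]-2-[(4R,8R)-4,8,12-trimethyltridecyl]-1-oxaspiro[4.4]non-6-ene (both C8 epimers)
Conditions: Me2CuLi (from MeLi and CuI), Me3SiCl, THF, −78 °C; Et3N, then aq. NH4Cl/NH3
Reagents that add atoms: lithium dimethylcuprate [Li+].C[Cu-]C; chlorotrimethylsilane C[Si](C)(C)Cl
Why: Silyl-chloride-accelerated conjugate addition of the Gilman cuprate puts the methyl on C8 and traps the regiodefined enolate as its silyl enol ether, a reaction that 4-silyloxycyclopentenones are known to tolerate (C8 configuration is irrelevant).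

Step 16
Reactants: 20 (2R,5S,9R)-2,7,8-trimethyl-6,9-bis(trimethylsilyloxy)-9-[(trimethylsilyl)ethynyl]-2-[(4R,8R)-4,8,12-trimethyltridecyl]-1-oxaspiro[4.4]non-6-ene
Product: 21 (2R,5R,9R)-2,7,8-trimethyl-9-[(trimethylsilyl)ethynyl]-9-(trimethylsilyloxy)-2-[(4R,8R)-4,8,12-trimethyltridecyl]-1-oxaspiro[4.4]non-7-en-6-one
Conditions: Pd(OAc)2 (1.1 equiv), MeCN, rt → 40 °C
Reagents that add atoms: none
Why: A second Saegusa–Ito oxidation (β-hydride elimination of the C8 hydrogen) gives the thermodynamically favoured tetrasubstituted enone.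

Step 17
Reactants: 21 (2R,5R,9R)-2,7,8-trimethyl-9-[(trimethylsilyl)ethynyl]-9-(trimethylsilyloxy)-2-[(4R,8R)-4,8,12-trimethyltridecyl]-1-oxaspiro[4.4]non-7-en-6-one
Product: 22 (2R,5R,9S)-9-ethynyl-9-hydroxy-2,7,8-trimethyl-2-[(4R,8R)-4,8,12-trimethyltridecyl]-1-oxaspiro[4.4]non-7-en-6-one
Conditions: Bu4NF, AcOH (1:1), THF, 0 °C → rt
Reagents that add atoms: none
Why: Buffered fluoride desilylation cleaves both the O–Si and the alkynyl C–Si bond, and the acetic acid keeps the medium non-basic so the β-hydroxy ketone does not undergo retro-aldol (the C9 descriptor changes only through CIP priorities).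

Step 18
Reactants: 22 (2R,5R,9S)-9-ethynyl-9-hydroxy-2,7,8-trimethyl-2-[(4R,8R)-4,8,12-trimethyltridecyl]-1-oxaspiro[4.4]non-7-en-6-one
Product: 23 (2R,5R,9S)-9-acetyl-9-hydroxy-2,7,8-trimethyl-2-[(4R,8R)-4,8,12-trimethyltridecyl]-1-oxaspiro[4.4]non-7-en-6-one
Conditions: HgSO4 (10 mol %), H2SO4 (cat.), H2O, THF, rt
Reagents that add atoms: water O
Why: HgSO4-catalysed Markovnikov hydration of the terminal alkyne (Kucherov reaction) gives the methyl ketone without touching a stereocentre, and Rupe rearrangement is impossible because neither neighbour of the carbinol carbon carries hydrogen.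

## Compound list

1 | (2E,7R,11R)-3,7,11,15-tetramethylhexadec-2-en-1-ol (natural phytol) | OC/C=C(C)/CCC[C@H](C)CCC[C@H](C)CCCC(C)C | starting material
2 | [(2R,3R)-3-methyl-3-[(4R,8R)-4,8,12-trimethyltridecyl]oxiran-2-yl]methanol | OC[C@H]1O[C@]1(C)CCC[C@H](C)CCC[C@H](C)CCCC(C)C | intermediate
3 | (3R,7R,11R)-3,7,11,15-tetramethylhexadecane-1,3-diol | OCC[C@](C)(O)CCC[C@H](C)CCC[C@H](C)CCCC(C)C | intermediate
4 | (3R,7R,11R)-3,7,11,15-tetramethyl-1,3-bis(triethylsilyloxy)hexadecane | CC[Si](CC)(CC)OCC[C@](C)(O[Si](CC)(CC)CC)CCC[C@H](C)CCC[C@H](C)CCCC(C)C | intermediate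
5 | (3R,7R,11R)-3,7,11,15-tetramethyl-3-(triethylsilyloxy)hexadecanal | O=CC[C@](C)(O[Si](CC)(CC)CC)CCC[C@H](C)CCC[C@H](C)CCCC(C)C | intermediate
6 | cyclopentane-1,3-dione | O=C1CCC(=O)C1 | starting material
7 | 2-[(3R,7R,11R)-3,7,11,15-tetramethyl-3-(triethylsilyloxy)hexadecylidene]cyclopentane-1,3-dione (not isolated) | O=C1CCC(=O)C1=CC[C@](C)(O[Si](CC)(CC)CC)CCC[C@H](C)CCC[C@H](C)CCCC(C)C | intermediate
8 | 2-[(3R,7R,11R)-3,7,11,15-tetramethyl-3-(triethylsilyloxy)hexadecyl]cyclopentane-1,3-dione | O=C1CCC(=O)C1CC[C@](C)(O[Si](CC)(CC)CC)CCC[C@H](C)CCC[C@H](C)CCCC(C)C | intermediate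
9 | 3-methoxy-2-[(3R,7R,11R)-3,7,11,15-tetramethyl-3-(triethylsilyloxy)hexadecyl]cyclopent-2-en-1-one | COC1=C(CC[C@](C)(O[Si](CC)(CC)CC)CCC[C@H](C)CCC[C@H](C)CCCC(C)C)C(=O)CC1 | intermediate
10 | 3-methoxy-2-[(3R,7R,11R)-3,7,11,15-tetramethyl-3-(triethylsilyloxy)hexadecyl]-1-[(trimethylsilyl)ethynyl]cyclopent-2-en-1-ol, both C1 epimers (not isolated) | COC1=C(CC[C@](C)(O[Si](CC)(CC)CC)CCC[C@H](C)CCC[C@H](C)CCCC(C)C)C(O)(C#C[Si](C)(C)C)CC1 | intermediate
11 | 2-[(3R,7R,11R)-3-hydroxy-3,7,11,15-tetramethylhexadecyl]-3-[(trimethylsilyl)ethynyl]cyclopent-2-en-1-one | C[Si](C)(C)C#CC1=C(CC[C@](C)(O)CCC[C@H](C)CCC[C@H](C)CCCC(C)C)C(=O)CC1 | intermediate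
12 | (1R)-2-[(3R,7R,11R)-3-hydroxy-3,7,11,15-tetramethylhexadecyl]-3-[(trimethylsilyl)ethynyl]cyclopent-2-en-1-ol | O[C@@H]1CCC(C#C[Si](C)(C)C)=C1CC[C@](C)(O)CCC[C@H](C)CCC[C@H](C)CCCC(C)C | intermediate
13 | (1R,2R,5R)-1-[(3R,7R,11R)-3-hydroxy-3,7,11,15-tetramethylhexadecyl]-5-[(trimethylsilyl)ethynyl]-6-oxabicyclo[3.1.0]hexan-2-ol, epoxide cis to the 2-OH (not isolated) | C[Si](C)(C)C#C[C@]12CC[C@@H](O)[C@@]1(CC[C@](C)(O)CCC[C@H](C)CCC[C@H](C)CCCC(C)C)O2 | intermediate
14 | (2R,5S,6R,9R)-2-methyl-6-[(trimethylsilyl)ethynyl]-2-[(4R,8R)-4,8,12-trimethyltridecyl]-1-oxaspiro[4.4]nonane-6,9-diol | C[Si](C)(C)C#C[C@]1(O)CC[C@@H](O)[C@@]12CC[C@@](C)(CCC[C@H](C)CCC[C@H](C)CCCC(C)C)O2 | intermediate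
15 | (2R,5R,9R)-9-hydroxy-2-methyl-9-[(trimethylsilyl)ethynyl]-2-[(4R,8R)-4,8,12-trimethyltridecyl]-1-oxaspiro[4.4]nonan-6-one | C[Si](C)(C)C#C[C@]1(O)CCC(=O)[C@@]12CC[C@@](C)(CCC[C@H](C)CCC[C@H](C)CCCC(C)C)O2 | intermediate
16 | (2R,5R,9R)-2-methyl-9-[(trimethylsilyl)ethynyl]-9-(trimethylsilyloxy)-2-[(4R,8R)-4,8,12-trimethyltridecyl]-1-oxaspiro[4.4]nonan-6-one | C[Si](C)(C)C#C[C@]1(O[Si](C)(C)C)CCC(=O)[C@@]12CC[C@@](C)(CCC[C@H](C)CCC[C@H](C)CCCC(C)C)O2 | intermediate
17 | (2R,5R,9R)-2,7-dimethyl-9-[(trimethylsilyl)ethynyl]-9-(trimethylsilyloxy)-2-[(4R,8R)-4,8,12-trimethyltridecyl]-1-oxaspiro[4.4]nonan-6-one, both C7 epimers | C[Si](C)(C)C#C[C@]1(O[Si](C)(C)C)CC(C)C(=O)[C@@]12CC[C@@](C)(CCC[C@H](C)CCC[C@H](C)CCCC(C)C)O2 | intermediate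
18 | (2R,5S,9R)-2,7-dimethyl-6,9-bis(trimethylsilyloxy)-9-[(trimethylsilyl)ethynyl]-2-[(4R,8R)-4,8,12-trimethyltridecyl]-1-oxaspiro[4.4]non-6-ene | C[Si](C)(C)C#C[C@]1(O[Si](C)(C)C)CC(C)=C(O[Si](C)(C)C)[C@@]12CC[C@@](C)(CCC[C@H](C)CCC[C@H](C)CCCC(C)C)O2 | intermediate
19 | (2R,5R,9R)-2,7-dimethyl-9-[(trimethylsilyl)ethynyl]-9-(trimethylsilyloxy)-2-[(4R,8R)-4,8,12-trimethyltridecyl]-1-oxaspiro[4.4]non-7-en-6-one | C[Si](C)(C)C#C[C@]1(O[Si](C)(C)C)C=C(C)C(=O)[C@@]12CC[C@@](C)(CCC[C@H](C)CCC[C@H](C)CCCC(C)C)O2 | intermediate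
20 | (2R,5S,9R)-2,7,8-trimethyl-6,9-bis(trimethylsilyloxy)-9-[(trimethylsilyl)ethynyl]-2-[(4R,8R)-4,8,12-trimethyltridecyl]-1-oxaspiro[4.4]non-6-ene, both C8 epimers | C[Si](C)(C)C#C[C@]1(O[Si](C)(C)C)C(C)C(C)=C(O[Si](C)(C)C)[C@@]12CC[C@@](C)(CCC[C@H](C)CCC[C@H](C)CCCC(C)C)O2 | intermediate
21 | (2R,5R,9R)-2,7,8-trimethyl-9-[(trimethylsilyl)ethynyl]-9-(trimethylsilyloxy)-2-[(4R,8R)-4,8,12-trimethyltridecyl]-1-oxaspiro[4.4]non-7-en-6-one | C[Si](C)(C)C#C[C@]1(O[Si](C)(C)C)C(C)=C(C)C(=O)[C@@]12CC[C@@](C)(CCC[C@H](C)CCC[C@H](C)CCCC(C)C)O2 | intermediate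
22 | (2R,5R,9S)-9-ethynyl-9-hydroxy-2,7,8-trimethyl-2-[(4R,8R)-4,8,12-trimethyltridecyl]-1-oxaspiro[4.4]non-7-en-6-one | C#C[C@]1(O)C(C)=C(C)C(=O)[C@@]12CC[C@@](C)(CCC[C@H](C)CCC[C@H](C)CCCC(C)C)O2 | intermediate
23 | (2R,5R,9S)-9-acetyl-9-hydroxy-2,7,8-trimethyl-2-[(4R,8R)-4,8,12-trimethyltridecyl]-1-oxaspiro[4.4]non-7-en-6-one | CC(=O)[C@]1(O)C(C)=C(C)C(=O)[C@@]12CC[C@@](C)(CCC[C@H](C)CCC[C@H](C)CCCC(C)C)O2 | target

## Step count and risks

Total step count: 18. Longest linear sequence: 18 steps (1 → 23); compound 6 enters at step 5.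

The three steps most likely to fail:

**Step 8 (CBS reduction).** The ketone is flanked by a tetrasubstituted, alkynyl-bearing alkene, so the enantioselectivity may be lower than for simple 2-substituted enones. The fallback sets out from 11 and returns at 12. Luche reduction (NaBH4, CeCl3·7H2O, MeOH, −78 °C) gives the 1:1 mixture of carbinol epimers F1. Kinetic resolution with immobilised Candida antarctica lipase B and vinyl acetate acylates only the (1R)-epimer (Kazlauskas rule, large group = substituted alkenyl side) to the (1R)-acetate F2. F2 is separated from the unreacted (1S)-alcohol F3, which is returned to 11 with MnO2. i-Bu2AlH in CH2Cl2 at −78 °C removes the acetate from F2 and gives 12.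

**Step 9 (directed epoxidation and spiro ring closure).** The tetrasubstituted enyne may epoxidise slowly, and an acid-promoted opening could give some six-membered ether by attack at the propargylic carbon. The fallback sets out from 9 and returns at 14; it separates epoxidation from ring closure and closes the ring as an alkoxide SN2 reaction. Me3SiC≡CLi is added to 9 as in step 7, but adduct 10 is hydrolysed with aqueous oxalic acid at 0 °C so that the silyl ether is kept, giving the silyl-protected enynone F4. CBS reduction as in step 8 gives the silyl-protected (1R)-allylic alcohol F5. VO(acac)2/t-BuOOH gives the silyl-protected syn-epoxy alcohol F6, which is isolable because the nucleophile is masked. HF·pyridine in THF/pyridine removes the triethylsilyl group and gives 13 as an isolated compound. NaH in THF then closes the ring by 5-exo-tet alkoxide opening to 14 (Baldwin-favoured, no cationic character, and no Payne shift possible for the cis epoxy alcohol).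

**Step 16 (Saegusa oxidation to the tetrasubstituted enone).** β-Hydride elimination may go toward the C7 methyl (exocyclic methylene), or the hindered palladium enolate may react sluggishly. The fallback sets out from 20 and returns at 21 by bromination and dehydrobromination. N-Bromosuccinimide in THF at 0 °C converts silyl enol ether 20 into the tertiary α-bromo ketone F7. Li2CO3 and LiBr in DMF at 100 °C eliminate HBr to give the thermodynamically preferred endocyclic enone 21.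

## Further compounds

F1 | step 8 | 2-[(3R,7R,11R)-3-hydroxy-3,7,11,15-tetramethylhexadecyl]-3-[(trimethylsilyl)ethynyl]cyclopent-2-en-1-ol, 1:1 mixture of C1 epimers | OC1CCC(C#C[Si](C)(C)C)=C1CC[C@](C)(O)CCC[C@H](C)CCC[C@H](C)CCCC(C)C
F2 | step 8 | (1R)-2-[(3R,7R,11R)-3-hydroxy-3,7,11,15-tetramethylhexadecyl]-3-[(trimethylsilyl)ethynyl]cyclopent-2-en-1-yl acetate | CC(=O)O[C@@H]1CCC(C#C[Si](C)(C)C)=C1CC[C@](C)(O)CCC[C@H](C)CCC[C@H](C)CCCC(C)C
F3 | step 8 | (1S)-2-[(3R,7R,11R)-3-hydroxy-3,7,11,15-tetramethylhexadecyl]-3-[(trimethylsilyl)ethynyl]cyclopent-2-en-1-ol | O[C@H]1CCC(C#C[Si](C)(C)C)=C1CC[C@](C)(O)CCC[C@H](C)CCC[C@H](C)CCCC(C)C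
F4 | step 9 | 2-[(3R,7R,11R)-3,7,11,15-tetramethyl-3-(triethylsilyloxy)hexadecyl]-3-[(trimethylsilyl)ethynyl]cyclopent-2-en-1-one | C[Si](C)(C)C#CC1=C(CC[C@](C)(O[Si](CC)(CC)CC)CCC[C@H](C)CCC[C@H](C)CCCC(C)C)C(=O)CC1
F5 | step 9 | (1R)-2-[(3R,7R,11R)-3,7,11,15-tetramethyl-3-(triethylsilyloxy)hexadecyl]-3-[(trimethylsilyl)ethynyl]cyclopent-2-en-1-ol | O[C@@H]1CCC(C#C[Si](C)(C)C)=C1CC[C@](C)(O[Si](CC)(CC)CC)CCC[C@H](C)CCC[C@H](C)CCCC(C)C
F6 | step 9 | (1R,2R,5R)-1-[(3R,7R,11R)-3,7,11,15-tetramethyl-3-(triethylsilyloxy)hexadecyl]-5-[(trimethylsilyl)ethynyl]-6-oxabicyclo[3.1.0]hexan-2-ol | C[Si](C)(C)C#C[C@]12CC[C@@H](O)[C@@]1(CC[C@](C)(O[Si](CC)(CC)CC)CCC[C@H](C)CCC[C@H](C)CCCC(C)C)O2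
F7 | step 16 | (2R,5R,9R)-7-bromo-2,7,8-trimethyl-9-[(trimethylsilyl)ethynyl]-9-(trimethylsilyloxy)-2-[(4R,8R)-4,8,12-trimethyltridecyl]-1-oxaspiro[4.4]nonan-6-one, mixture at C7 and C8 | C[Si](C)(C)C#C[C@]1(O[Si](C)(C)C)C(C)C(C)(Br)C(=O)[C@@]12CC[C@@](C)(CCC[C@H](C)CCC[C@H](C)CCCC(C)C)O2
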